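**Retrosynthetic overview** (locants C1–C8a are those of the octahydronaphthalene name of the target)
1. Target ⇐ bicyclic 2-methylcyclohexenone (C5 ketone, C6=C7) by tosylhydrazone reduction with 1,3-transposition, which removes the oxygen and places the C5=C6 double bond.
2. Enone ⇐ acyclic ethyl-ketone/enal: intramolecular Michael addition closes ring B (C4a–C8a), then intramolecular aldol condensation closes ring A.
3. Keto-enal ⇐ allylic carbamate by allyl cyanate-to-isocyanate [3,3] rearrangement, which sets the C1 quaternary C–N centre and the E-enal precursor.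
4. Allylic carbamate ⇐ B-alkyl Suzuki union of fragment 1 (chloro-oxane ketal alkene, from geraniol) with fragment 2 (Z-iodoalkenyl carbamate, from methyl dimethoxyacetate).
5. Ring order: oxane (chloroetherification) → ring B (Michael) → ring A (aldol).

Assumption: a two-stage operation run without isolating the intermediate counts as one step; such intermediates carry their own numbers.

**Fragment 1**

Step 1
Reactants: 1 geraniol
Product: 2 [(2S,3S)-3-methyl-3-(4-methylpent-3-en-1-yl)oxiran-2-yl]methanol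
Conditions: Ti(OiPr)4 (cat.), L-(+)-diethyl tartrate (cat.), t-BuOOH, 4 Å MS, CH2Cl2, −20 °C
Reagents that add atoms: tert-butyl hydroperoxide, CC(C)(C)OO
Why: Sharpless asymmetric epoxidation delivers oxygen to one face of the allylic alcohol, setting both epoxide carbons (S,S) and thereby the future oxane C2 centre.

Step 2
Reactants: 2 [(2S,3S)-3-methyl-3-(4-methylpent-3-en-1-yl)oxiran-2-yl]methanol
Product: 3 (3S)-3,7-dimethyloct-6-ene-1,3-diol
Conditions: NaAlH2(OCH2CH2OCH3)2, THF, 0 °C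
Reagents that add atoms: none
Why: Alkoxy-aluminate-directed hydride opening of the 2,3-epoxy alcohol at C2 gives the 1,3-diol with the tertiary C–O centre retained.

Step 3
Reactants: 3 (3S)-3,7-dimethyloct-6-ene-1,3-diol
Product: 4 2-[(2S,5R)-5-chloro-2,6,6-trimethyloxan-2-yl]ethan-1-ol
Conditions: N-chlorosuccinimide, (CF3)2CHOH, 0 °C; chromatographic separation from the C5 epimer
Reagents that add atoms: N-chlorosuccinimide, O=C1CCC(=O)N1Cl
Why: 6-endo chloroetherification, in which the tertiary alcohol opens the chloriranium ion at its tertiary carbon through a chair transition state (Cl and hydroxyethyl equatorial, methyl axial); the preference over the C5 epimer is expected to be only modest, hence the separation.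

Step 4
Reactants: 4 2-[(2S,5R)-5-chloro-2,6,6-trimethyloxan-2-yl]ethan-1-ol
Product: 5 [(2S,5R)-5-chloro-2,6,6-trimethyloxan-2-yl]acetaldehyde
Conditions: TEMPO (cat.), PhI(OAc)2, CH2Cl2, rt
Reagents that add atoms: none
Why: Oxoammonium (TEMPO) oxidation of the primary alcohol stops at the aldehyde and leaves ether, chloride and stereocentres untouched.

Step 5
Reactants: 5 [(2S,5R)-5-chloro-2,6,6-trimethyloxan-2-yl]acetaldehyde; 6 1-bromobutan-2-one
Product: 8 (5S)-5-[(2S,5R)-5-chloro-2,6,6-trimethyloxan-2-yl]hept-6-en-3-one, via keto aldehyde 7 (not isolated)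
Conditions: trans-2-tert-butyl-3,5-dimethylimidazolidin-4-one·TfOH (20 mol %, enantiomer that delivers the 2R aldehyde), Ru(bpy)3Cl2 (0.5 mol %), 2,6-lutidine, DMF, visible light, rt; crude aldehyde then Ph3PCH3Br, KOtBu, THF, −78→0 °C
Reagents that add atoms: methyltriphenylphosphonium bromide, C[P+](c1ccccc1)(c1ccccc1)c1ccccc1.[Br-]
Why: Enamine/photoredox organocatalytic α-alkylation sets the new centre under catalyst control, and Wittig methylenation of the crude aldehyde (faster than the ketone) avoids epimerisation.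

Step 6
Reactants: 8 (5S)-5-[(2S,5R)-5-chloro-2,6,6-trimethyloxan-2-yl]hept-6-en-3-one
Product: 9 2-{(2S)-2-[(2S,5R)-5-chloro-2,6,6-trimethyloxan-2-yl]but-3-en-1-yl}-2-ethyl-1,3-dioxolane
Conditions: Me3SiOCH2CH2OSiMe3, Me3SiOTf (cat.), CH2Cl2, −78 °C
Reagents that add atoms: 1,2-bis(trimethylsilyloxy)ethane, C[Si](C)(C)OCCO[Si](C)(C)C
Why: Noyori ketalisation under aprotic conditions masks the ketone for the later hydroboration and hydride steps without touching the tertiary ether.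

**Fragment 2**

Step 7
Reactants: 10 methyl 2,2-dimethoxyacetate
Product: 11 N,2,2-trimethoxy-N-methylacetamide
Conditions: MeNH(OMe)·HCl, i-PrMgCl, THF, −20 °C
Reagents that add atoms: N,O-dimethylhydroxylamine hydrochloride, CNOC.Cl
Why: Weinreb amide formation by aminolysis of the ester with the chloromagnesium amide.

Step 8
Reactants: 11 N,2,2-trimethoxy-N-methylacetamide
Product: 12 1,1-dimethoxypent-3-yn-2-one
Conditions: CH3C≡CMgBr, THF, 0 °C; aq NH4Cl
Reagents that add atoms: 1-propynylmagnesium bromide, CC#C[Mg]Br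
Why: Weinreb ketone synthesis, where the chelated tetrahedral intermediate prevents over-addition of the alkynyl Grignard reagent.

Step 9
Reactants: 12 1,1-dimethoxypent-3-yn-2-one
Product: 13 (2S)-1,1-dimethoxypent-3-yn-2-ol
Conditions: RuCl[(R,R)-TsDPEN](p-cymene) (1 mol %), i-PrOH, rt
Reagents that add atoms: none
Why: Noyori asymmetric transfer hydrogenation of an ynone, with the alkyne in the catalyst π-site so that the (R,R) catalyst is expected to give the (S)-carbinol.

Step 10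
Reactants: 13 (2S)-1,1-dimethoxypent-3-yn-2-ol
Product: 15 (2S,3Z)-4-iodo-1,1-dimethoxypent-3-en-2-ol, via alkenylalanate 14 (not isolated)
Conditions: NaAlH2(OCH2CH2OCH3)2, THF, 0 °C→rt; then I2, −78 °C
Reagents that add atoms: iodine, II
Why: Hydroxyl-directed trans-hydroalumination puts aluminium on the distal alkyne carbon, and iodinolysis with retention gives the Z-vinyl iodide without touching the carbinol centre.

Step 11
Reactants: 15 (2S,3Z)-4-iodo-1,1-dimethoxypent-3-en-2-ol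
Product: 17 (2S,3Z)-4-iodo-1,1-dimethoxypent-3-en-2-yl carbamate, via trichloroacetyl carbamate 16 (not isolated)
Conditions: Cl3CC(O)NCO, CH2Cl2, 0 °C; then K2CO3 (cat.), MeOH, rt
Reagents that add atoms: trichloroacetyl isocyanate, O=C=NC(=O)C(Cl)(Cl)Cl
Why: Carbamoylation of the alcohol by an acyl isocyanate followed by methanolysis of the trichloroacetyl group, with no stereocentre involved.

**Union and endgame**

Step 12
Reactants: 9 2-{(2S)-2-[(2S,5R)-5-chloro-2,6,6-trimethyloxan-2-yl]but-3-en-1-yl}-2-ethyl-1,3-dioxolane; 17 (2S,3Z)-4-iodo-1,1-dimethoxypent-3-en-2-yl carbamate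
Product: 19 (2S,3Z,7R)-7-[(2S,5R)-5-chloro-2,6,6-trimethyloxan-2-yl]-8-(2-ethyl-1,3-dioxolan-2-yl)-1,1-dimethoxy-4-methyloct-3-en-2-yl carbamate, via alkylborane 18 (not isolated)
Conditions: 9-BBN-H, THF, rt; then 17, PdCl2(dppf), AsPh3, Cs2CO3, DMF/H2O, rt
Reagents that add atoms: none
Why: B-alkyl Suzuki–Miyaura coupling, in which anti-Markovnikov hydroboration of the terminal alkene is followed by sp3–sp2 coupling with retention of the Z geometry.

Step 13
Reactants: 19 (2S,3Z,7R)-7-[(2S,5R)-5-chloro-2,6,6-trimethyloxan-2-yl]-8-(2-ethyl-1,3-dioxolan-2-yl)-1,1-dimethoxy-4-methyloct-3-en-2-yl carbamate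
Product: 22 N-[(2E,4R,7R)-7-[(2S,5R)-5-chloro-2,6,6-trimethyloxan-2-yl]-8-(2-ethyl-1,3-dioxolan-2-yl)-1,1-dimethoxy-4-methyloct-2-en-4-yl]formamide, via allyl cyanate 20 (not isolated), via allyl isocyanate 21 (not isolated)
Conditions: (CF3CO)2O, Et3N, CH2Cl2, −78→0 °C; solvent exchange; LiBHEt3, THF, −78 °C
Reagents that add atoms: none
Why: Ichikawa allyl cyanate-to-isocyanate [3,3] sigmatropic rearrangement through a chair transition state (acetal carbon equatorial, Z-substituent enforcing it) transfers the C–O chirality to the new quaternary C–N centre (R) and gives the E-alkene, and hydride addition to the isocyanate gives the formamide.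

Step 14
Reactants: 22 N-[(2E,4R,7R)-7-[(2S,5R)-5-chloro-2,6,6-trimethyloxan-2-yl]-8-(2-ethyl-1,3-dioxolan-2-yl)-1,1-dimethoxy-4-methyloct-2-en-4-yl]formamide
Product: 25 N-[(1R,4R,4aR,8aR)-4-[(2S,5R)-5-chloro-2,6,6-trimethyloxan-2-yl]-1,6-dimethyl-5-oxo-1,2,3,4,4a,5,8,8a-octahydronaphthalen-1-yl]formamide, via keto enal 23 (not isolated), via Michael adduct 24 (not isolated)
Conditions: 2 M HCl, THF, rt; neutralise; then piperidine, AcOH, PhMe, 70 °C
Reagents that add atoms: water, O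
Why: After acetal/ketal hydrolysis, a 6-exo intramolecular Michael addition of the ketone α-carbon to the enal closes ring B through a chair transition state with oxanyl, formamido, acyl and side chain all equatorial (the axial C1 methyl forbids an axial acyl group), setting C4a and C8a trans, and an intramolecular aldol condensation then closes ring A (Robinson-type sequence; the only ring sizes possible are six-membered).

Step 15
Reactants: 25 N-[(1R,4R,4aR,8aR)-4-[(2S,5R)-5-chloro-2,6,6-trimethyloxan-2-yl]-1,6-dimethyl-5-oxo-1,2,3,4,4a,5,8,8a-octahydronaphthalen-1-yl]formamide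
Product: 28 N-[(1R,4R,4aR,8aR)-4-[(2S,5R)-5-chloro-2,6,6-trimethyloxan-2-yl]-1,6-dimethyl-1,2,3,4,4a,7,8,8a-octahydronaphthalen-1-yl]formamide, via tosylhydrazone 26 (not isolated), via allylic diazene 27 (not isolated)
Conditions: TsNHNH2, EtOH, 60 °C; evaporate; catecholborane, CHCl3, 0 °C; then NaOAc·3H2O, 65 °C
Reagents that add atoms: none
Why: Kabalka reduction of the enone tosylhydrazone gives an allylic diazene whose retro-ene loss of N2 delivers hydrogen to C7 and moves the double bond to C5=C6 (the carvone-to-limonene pattern), with no stereocentre affected.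

**Compound list**
1 | geraniol, (2E)-3,7-dimethylocta-2,6-dien-1-ol | CC(C)=CCC/C(C)=C/CO | starting material
2 | [(2S,3S)-3-methyl-3-(4-methylpent-3-en-1-yl)oxiran-2-yl]methanol | OC[C@@H]1O[C@@]1(C)CCC=C(C)C | intermediate
3 | (3S)-3,7-dimethyloct-6-ene-1,3-diol | OCC[C@@](C)(O)CCC=C(C)C | intermediate
4 | 2-[(2S,5R)-5-chloro-2,6,6-trimethyloxan-2-yl]ethan-1-ol | OCC[C@]1(C)CC[C@@H](Cl)C(C)(C)O1 | intermediate
5 | [(2S,5R)-5-chloro-2,6,6-trimethyloxan-2-yl]acetaldehyde | O=CC[C@]1(C)CC[C@@H](Cl)C(C)(C)O1 | intermediate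
6 | 1-bromobutan-2-one | CCC(=O)CBr | starting material
7 | (2R)-2-[(2S,5R)-5-chloro-2,6,6-trimethyloxan-2-yl]-4-oxohexanal | O=C[C@H](CC(=O)CC)[C@]1(C)CC[C@@H](Cl)C(C)(C)O1 | intermediate
8 | (5S)-5-[(2S,5R)-5-chloro-2,6,6-trimethyloxan-2-yl]hept-6-en-3-one | C=C[C@H](CC(=O)CC)[C@]1(C)CC[C@@H](Cl)C(C)(C)O1 | intermediate
9 | 2-{(2S)-2-[(2S,5R)-5-chloro-2,6,6-trimethyloxan-2-yl]but-3-en-1-yl}-2-ethyl-1,3-dioxolane (fragment 1) | C=C[C@H](CC1(CC)OCCO1)[C@]2(C)CC[C@@H](Cl)C(C)(C)O2 | intermediate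
10 | methyl 2,2-dimethoxyacetate | COC(OC)C(=O)OC | starting material
11 | N,2,2-trimethoxy-N-methylacetamide | COC(OC)C(=O)N(C)OC | intermediate
12 | 1,1-dimethoxypent-3-yn-2-one | CC#CC(=O)C(OC)OC | intermediate
13 | (2S)-1,1-dimethoxypent-3-yn-2-ol | CC#C[C@H](O)C(OC)OC | intermediate
14 | sodium cyclic alkenylalanate (Al on C4 and on the carbinol O, two 2-methoxyethoxy ligands) | C/C1=C/[C@@H](C(OC)OC)O[Al-]1(OCCOC)OCCOC.[Na+] | intermediate
15 | (2S,3Z)-4-iodo-1,1-dimethoxypent-3-en-2-ol | C/C(I)=C/[C@H](O)C(OC)OC | intermediate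
16 | (2S,3Z)-4-iodo-1,1-dimethoxypent-3-en-2-yl N-(trichloroacetyl)carbamate | C/C(I)=C/[C@H](OC(=O)NC(=O)C(Cl)(Cl)Cl)C(OC)OC | intermediate
17 | (2S,3Z)-4-iodo-1,1-dimethoxypent-3-en-2-yl carbamate (fragment 2) | C/C(I)=C/[C@H](OC(N)=O)C(OC)OC | intermediate
18 | 9-{(3R)-3-[(2S,5R)-5-chloro-2,6,6-trimethyloxan-2-yl]-4-(2-ethyl-1,3-dioxolan-2-yl)butyl}-9-borabicyclo[3.3.1]nonane | C1CC2CCCC(C1)B2CC[C@H](CC3(CC)OCCO3)[C@]4(C)CC[C@@H](Cl)C(C)(C)O4 | intermediate
19 | (2S,3Z,7R)-7-[(2S,5R)-5-chloro-2,6,6-trimethyloxan-2-yl]-8-(2-ethyl-1,3-dioxolan-2-yl)-1,1-dimethoxy-4-methyloct-3-en-2-yl carbamate | C/C(CC[C@H](CC1(CC)OCCO1)[C@]2(C)CC[C@@H](Cl)C(C)(C)O2)=C/[C@H](OC(N)=O)C(OC)OC | intermediate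
20 | the cyanate (O–C≡N) of the same (2S,3Z,7R) allylic alcohol | C/C(CC[C@H](CC1(CC)OCCO1)[C@]2(C)CC[C@@H](Cl)C(C)(C)O2)=C/[C@H](OC#N)C(OC)OC | intermediate
21 | (2E,4R,7R)-4-isocyanato analogue of 22 (N=C=O in place of NHCHO) | COC(OC)/C=C/[C@](C)(N=C=O)CC[C@H](CC1(CC)OCCO1)[C@]2(C)CC[C@@H](Cl)C(C)(C)O2 | intermediate
22 | N-[(2E,4R,7R)-7-[(2S,5R)-5-chloro-2,6,6-trimethyloxan-2-yl]-8-(2-ethyl-1,3-dioxolan-2-yl)-1,1-dimethoxy-4-methyloct-2-en-4-yl]formamide | COC(OC)/C=C/[C@](C)(NC=O)CC[C@H](CC1(CC)OCCO1)[C@]2(C)CC[C@@H](Cl)C(C)(C)O2 | intermediate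
23 | N-[(2E,4R,7R)-7-[(2S,5R)-5-chloro-2,6,6-trimethyloxan-2-yl]-4-methyl-1,9-dioxoundec-2-en-4-yl]formamide | O=C/C=C/[C@](C)(NC=O)CC[C@H](CC(=O)CC)[C@]1(C)CC[C@@H](Cl)C(C)(C)O1 | intermediate
24 | N-[(1R,2R,3R,4R)-4-[(2S,5R)-5-chloro-2,6,6-trimethyloxan-2-yl]-1-methyl-2-(2-oxoethyl)-3-propanoylcyclohexyl]formamide | CCC(=O)[C@@H]1[C@@H](CC=O)[C@](C)(NC=O)CC[C@H]1[C@]2(C)CC[C@@H](Cl)C(C)(C)O2 | intermediate
25 | N-[(1R,4R,4aR,8aR)-4-[(2S,5R)-5-chloro-2,6,6-trimethyloxan-2-yl]-1,6-dimethyl-5-oxo-1,2,3,4,4a,5,8,8a-octahydronaphthalen-1-yl]formamide | CC1=CC[C@@H]2[C@@H](C1=O)[C@@H](CC[C@@]2(C)NC=O)[C@]3(C)CC[C@@H](Cl)C(C)(C)O3 | intermediate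
26 | N-tosylhydrazone of 25 at C5 | CC1=CC[C@@H]2[C@@H](C1=NNS(=O)(=O)c4ccc(C)cc4)[C@@H](CC[C@@]2(C)NC=O)[C@]3(C)CC[C@@H](Cl)C(C)(C)O3 | intermediate
27 | C5 allylic diazene (C5–N=NH, C6=C7 still in place) | CC1=CC[C@@H]2[C@@H](C1N=N)[C@@H](CC[C@@]2(C)NC=O)[C@]3(C)CC[C@@H](Cl)C(C)(C)O3 | intermediate
28 | N-[(1R,4R,4aR,8aR)-4-[(2S,5R)-5-chloro-2,6,6-trimethyloxan-2-yl]-1,6-dimethyl-1,2,3,4,4a,7,8,8a-octahydronaphthalen-1-yl]formamide | CC1=C[C@@H]2[C@@H](CC1)[C@](C)(NC=O)CC[C@H]2[C@]1(C)CC[C@@H](Cl)C(C)(C)O1 | target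

**Totals**
Total step count: 15. Longest linear sequence: 10 steps (steps 1–6 then 12–15, geraniol to target); the fragment 2 branch is steps 7–11.

**Steps most likely to fail, with fallbacks**

Step 5 (radical α-alkylation of an aldehyde next to a quaternary ether carbon). The fallback sets out from 5 and returns at 8. A diarylprolinol silyl ether catalyses the Michael addition of 5 to 2-nitrobut-1-ene, giving the γ-nitro aldehyde (2R)-2-[(2S,5R)-5-chloro-2,6,6-trimethyloxan-2-yl]-4-nitrohexanal F3. Methylenation (Ph3P=CH2, excess) gives (2S,5R)-5-chloro-2,6,6-trimethyl-2-[(3S)-5-nitrohept-1-en-3-yl]oxane F4. A reductive Nef reaction (aqueous TiCl3, NH4OAc buffer) then unveils the ketone 8.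

Step 3 (modest diastereoselectivity, and competing ene-type allylic chlorination). The fallback sets out from 3 and returns at 4, and fixes the chloride configuration by reagent control. Shi epoxidation (fructose-derived ketone enantiomer that gives the 6R epoxide, KHSO5, buffered MeCN/H2O) gives (3S)-5-[(2R)-3,3-dimethyloxiran-2-yl]-3-methylpentane-1,3-diol F1. Camphorsulfonic acid induces 5-exo opening with inversion to 2-[(2S,5S)-5-(2-hydroxypropan-2-yl)-2-methyloxolan-2-yl]ethan-1-ol F2. Ionisation of the tertiary carbinol (Me3SiCl, ZnCl2 cat., CH2Cl2, 0 °C; aqueous work-up) forms the bicyclic oxonium ion. Chloride opens it at the secondary carbon with inversion; because the tertiary chloride re-ionises, the ring-expanded secondary chloride 4 should accumulate.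

Step 15 (hydrazone formation at a flanked enone carbonyl, possible conjugate addition of the hydrazide). The fallback sets out from 25 and returns at 28. 1,4-Reduction with LiBH(s-Bu)3 (THF, −78 °C, excess to cover the N–H) gives the regiodefined C5–C6 enolate. Trapping with N-(5-chloropyridin-2-yl)triflimide gives (4aR,5R,8R,8aR)-8-[(2S,5R)-5-chloro-2,6,6-trimethyloxan-2-yl]-5-formamido-2,5-dimethyl-3,4,4a,5,6,7,8,8a-octahydronaphthalen-1-yl trifluoromethanesulfonate F5. Pd(OAc)2/PPh3, HCO2H, n-Bu3N, DMF, 60 °C then replaces the triflate by hydrogen to give 28.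

Further compounds
F1 | step 3 | (3S)-5-[(2R)-3,3-dimethyloxiran-2-yl]-3-methylpentane-1,3-diol | OCC[C@@](C)(O)CC[C@H]1OC1(C)C
F2 | step 3 | 2-[(2S,5S)-5-(2-hydroxypropan-2-yl)-2-methyloxolan-2-yl]ethan-1-ol | OCC[C@]1(C)CC[C@H](O1)C(C)(C)O
F3 | step 5 | (2R)-2-[(2S,5R)-5-chloro-2,6,6-trimethyloxan-2-yl]-4-nitrohexanal | O=C[C@H](CC(CC)[N+](=O)[O-])[C@]1(C)CC[C@@H](Cl)C(C)(C)O1
F4 | step 5 | (2S,5R)-5-chloro-2,6,6-trimethyl-2-[(3S)-5-nitrohept-1-en-3-yl]oxane | C=C[C@H](CC(CC)[N+](=O)[O-])[C@]1(C)CC[C@@H](Cl)C(C)(C)O1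
F5 | step 15 | (4aR,5R,8R,8aR)-8-[(2S,5R)-5-chloro-2,6,6-trimethyloxan-2-yl]-5-formamido-2,5-dimethyl-3,4,4a,5,6,7,8,8a-octahydronaphthalen-1-yl trifluoromethanesulfonate | CC1=C(OS(=O)(=O)C(F)(F)F)[C@@H]2[C@@H](CC1)[C@](C)(NC=O)CC[C@H]2[C@]3(C)CC[C@@H](Cl)C(C)(C)O3
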